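The C2=C3 enol-ether double bond of a flat chromone, polarised by the C4 carbonyl so that C2 is electrophilic, is the handle for the central disconnection: the bond between C2 of the dihydropyranone ring and the ipso carbon (C1') of the 4-methoxyphenyl ring. The key step is a Pd(II)/pyridine-oxazoline-catalysed asymmetric conjugate addition of 4-methoxyphenylboronic acid. In one operation it joins both halves, saturates C2–C3 and sets the only stereocentre (C2, S) by catalyst control. The precursor is achiral 5-hydroxy-7-methoxy-8-prenylchromone. Its prenyl group is placed at C8 beforehand by a para-Claisen–Cope shift from O5, regiodefined because O1 is already locked in the pyranone ring.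

Key step: step 4

Remark: the sense of induction of the Pd/t-BuPyOx catalyst is assumed to follow the model established for cyclic enones ((S)-ligand leading to the 2R series), so the (R)-ligand is specified; the required event is arylation of the Re face of C2 (O1 > C3 > H).

Step 1
Reactants: 1 1-(2,6-dihydroxy-4-methoxyphenyl)ethan-1-one
Product: 3 5-hydroxy-7-methoxy-4H-chromen-4-one, via enaminone 2 (not isolated)
Conditions: Me2NCH(OMe)2 (1.3 equiv), toluene, 90 °C; concentrate; then conc. HCl, CH2Cl2, 40 °C
Reagents that add atoms: N,N-dimethylformamide dimethyl acetal, COC(OC)N(C)C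
Why: Condensation of the acetyl CH3 with the amide acetal should give the enaminone, which closes to the pyranone by acid-promoted intramolecular oxa-Michael addition and loss of dimethylamine (enaminone route to chromones); the two phenols of 1 are equivalent, so only one chromone can form.

Step 2
Reactants: 3 5-hydroxy-7-methoxy-4H-chromen-4-one
Product: 4 7-methoxy-5-[(3-methylbut-2-en-1-yl)oxy]-4H-chromen-4-one
Conditions: prenyl bromide (1.5 equiv), K2CO3, DMF, 40 °C
Reagents that add atoms: prenyl bromide (1-bromo-3-methylbut-2-ene), CC(C)=CCBr
Why: Williamson ether synthesis (SN2 at the primary allylic bromide) on the only phenol of 3; the chelated phenoxide should alkylate on oxygen in a dipolar aprotic solvent.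

Step 3
Reactants: 4 7-methoxy-5-[(3-methylbut-2-en-1-yl)oxy]-4H-chromen-4-one
Product: 7 5-hydroxy-7-methoxy-8-(3-methylbut-2-en-1-yl)-4H-chromen-4-one, via Claisen dienone 5 (not isolated), via Cope dienone 6 (not isolated)
Conditions: Eu(fod)3 (10 mol %), CHCl3, 60 °C, sealed tube
Reagents that add atoms: none
Why: Lewis-acid-catalysed aromatic Claisen rearrangement to C6, Cope rearrangement to C8 and tautomerisation (para-Claisen–Cope rearrangement) should move the prenyl group from O5 to C8; because O1 is fixed in the pyranone ring the position para to O5 is unambiguously C8, and two successive [3,3] shifts return a normal (not reverse) prenyl group.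

Step 4
Reactants: 7 5-hydroxy-7-methoxy-8-(3-methylbut-2-en-1-yl)-4H-chromen-4-one; 8 (4-methoxyphenyl)boronic acid (2 equiv)
Product: 9 Flowerine, (2S)-5-hydroxy-7-methoxy-2-(4-methoxyphenyl)-8-(3-methylbut-2-en-1-yl)chroman-4-one
Conditions: Pd(OCOCF3)2 (10 mol %), (R)-t-BuPyOx (12 mol %), NH4PF6 (30 mol %), H2O (5 equiv), ClCH2CH2Cl, 50 °C
Reagents that add atoms: none
Why: Transmetalation of 8 to the cationic Pd(II)–pyridine-oxazoline complex gives an aryl–Pd species that adds syn across the C2=C3 bond of 7 (aryl to C2, Pd to C3), and protonolysis of the resulting palladium enolate by water releases the flavanone and returns Pd(II) without a redox cycle. This is the known Pd(II)/PyOx-catalysed asymmetric conjugate addition of arylboronic acids to chromones, a Miyaura–Hayashi-type 1,4-addition. No ring is closed; the pyranone ring is only saturated at C2–C3. The single new stereocentre C2 is set by the catalyst: the tert-butyl group of the ligand differentiates the two faces of the flat enone in the enantiodetermining carbopalladation, and the (R)-ligand is expected to deliver the aryl group to the Re face of C2, which corresponds to 2S. The step needs chemoselectivity for the enone over the trisubstituted prenyl olefin, which the far higher insertion reactivity of the polarised, unhindered C2=C3 bond should secure, helped by the O5–H···O4 hydrogen bond that raises the electrophilicity of C2. The neutral to weakly acidic medium avoids the base-induced ring opening to the chalcone that would racemise a 5-hydroxyflavanone.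

Compound list
1 | 1-(2,6-dihydroxy-4-methoxyphenyl)ethan-1-one | CC(=O)c1c(O)cc(OC)cc1O | starting material
2 | (E)-1-(2,6-dihydroxy-4-methoxyphenyl)-3-(dimethylamino)prop-2-en-1-one | CN(C)/C=C/C(=O)c1c(O)cc(OC)cc1O | intermediate (not isolated)
3 | 5-hydroxy-7-methoxy-4H-chromen-4-one | O=C1C=COc2cc(OC)cc(O)c12 | intermediate
4 | 7-methoxy-5-[(3-methylbut-2-en-1-yl)oxy]-4H-chromen-4-one | O=C1C=COc2cc(OC)cc(OCC=C(C)C)c12 | intermediate
5 | 7-methoxy-6-(2-methylbut-3-en-2-yl)-6H-chromene-4,5-dione (racemic at C6) | O=C1C=COC2=C1C(=O)C(C(C)(C)C=C)C(OC)=C2 | intermediate (not isolated)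
6 | 7-methoxy-8-(3-methylbut-2-en-1-yl)-8H-chromene-4,5-dione (racemic at C8) | O=C1C=COC2=C1C(=O)C=C(OC)C2CC=C(C)C | intermediate (not isolated)
7 | 5-hydroxy-7-methoxy-8-(3-methylbut-2-en-1-yl)-4H-chromen-4-one | O=C1C=COc2c(CC=C(C)C)c(OC)cc(O)c12 | intermediate
8 | (4-methoxyphenyl)boronic acid | COc1ccc(B(O)O)cc1 | starting material
9 | Flowerine, (2S)-5-hydroxy-7-methoxy-2-(4-methoxyphenyl)-8-(3-methylbut-2-en-1-yl)chroman-4-one | COc1ccc([C@@H]2CC(=O)c3c(O)cc(OC)c(CC=C(C)C)c3O2)cc1 | target

Total step count: 4. Longest linear sequence: 4 steps (1 → 3 → 4 → 7 → 9).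

Steps most likely to fail

Step 4. The carbopalladation of the electron-rich, internally hydrogen-bonded chromone may be slow, so that protodeboronation and homocoupling of 8 outrun the addition, or coordination of the phenol to palladium may erode turnover and enantioselectivity. The fallback sets out from 7 and comes back at 9. The phenol of 7 is masked with MOMCl and i-Pr2NEt in CH2Cl2 to give 7-methoxy-5-(methoxymethoxy)-8-(3-methylbut-2-en-1-yl)-4H-chromen-4-one F1. A Rh(I)/chiral diene-catalysed asymmetric 1,4-addition of 8 ([RhCl(C2H4)2]2, the diene enantiomer that arylates the Re face of C2, toluene/water with a catalytic amount of weak base, 40 °C) should then give (2S)-7-methoxy-5-(methoxymethoxy)-2-(4-methoxyphenyl)-8-(3-methylbut-2-en-1-yl)chroman-4-one F2. The peri MOM ether is removed with catalytic HCl in MeOH at room temperature, conditions under which the flavanone does not ring-open, to return 9.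

Step 3. The C6 dienone may enolise before the Cope shift, which would leave a reverse prenyl group at C6, or the allyl ether may ionise with loss of the prenyl group. The fallback sets out from 3 and comes back at 7. Compound 3 is methylated (MeI, K2CO3, DMF) to 5,7-dimethoxy-4H-chromen-4-one F3. Electrophilic iodination (NIS, catalytic TFA, MeCN), directed to C8 once O5 is capped, gives 8-iodo-5,7-dimethoxy-4H-chromen-4-one F4. Stille coupling with tributyl(3-methylbut-2-en-1-yl)stannane (Pd(PPh3)4, DMF, 90 °C) gives 5,7-dimethoxy-8-(3-methylbut-2-en-1-yl)-4H-chromen-4-one F5. Chelation-controlled cleavage of the peri methyl ether with BCl3 (CH2Cl2, −78 °C) returns 7.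

Step 1. The amide acetal may O-methylate the phenols, or ring closure of the enaminone may stall. The fallback sets out from 1 and comes back at 3. Claisen formylation of 1 with ethyl formate and NaH in THF should give, after acidification, 2,5-dihydroxy-7-methoxychroman-4-one F6 (the cyclic hemiacetal of the β-ketoaldehyde). Dehydration with catalytic H2SO4 in AcOH returns 3.

Further compounds
F1 | step 4 | 7-methoxy-5-(methoxymethoxy)-8-(3-methylbut-2-en-1-yl)-4H-chromen-4-one | O=C1C=COc2c(CC=C(C)C)c(OC)cc(OCOC)c12
F2 | step 4 | (2S)-7-methoxy-5-(methoxymethoxy)-2-(4-methoxyphenyl)-8-(3-methylbut-2-en-1-yl)chroman-4-one | COc1ccc([C@@H]2CC(=O)c3c(OCOC)cc(OC)c(CC=C(C)C)c3O2)cc1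
F3 | step 3 | 5,7-dimethoxy-4H-chromen-4-one | O=C1C=COc2cc(OC)cc(OC)c12
F4 | step 3 | 8-iodo-5,7-dimethoxy-4H-chromen-4-one | O=C1C=COc2c(I)c(OC)cc(OC)c12
F5 | step 3 | 5,7-dimethoxy-8-(3-methylbut-2-en-1-yl)-4H-chromen-4-one | O=C1C=COc2c(CC=C(C)C)c(OC)cc(OC)c12
F6 | step 1 | 2,5-dihydroxy-7-methoxychroman-4-one | O=C1CC(O)Oc2cc(OC)cc(O)c12
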